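3 questions wait on this flask; they stand below with the two earlier runs.

| flask | substrate | solid reagent | free catalyst | remark | time |
|---|---|---|---|---|---|
| midnight | 0.019 M | 1.2 equiv | 1.6 mol% | run made earlier |  |
| dawn | 0.029 M | 1.2 equiv | 1.6 mol% | run made earlier |  |
| flask | 0.039 M | 1.20 equiv | 1.6 mol% |  | 12 h |

- midnight (time / h: target / %, substrate / %): 0.667: 0.5, 100.0; 2.00: 3.2, 96.2; 3.00: 8.1, 92.4; 5.00: 17.0, 82.6; 8.00: 33.6, 66.2
- dawn (time / h: target / %, substrate / %): 1.33: 2.5, 98.2; 3.00: 9.2, 91.3; 4.00: 13.0, 86.9; 6.00: 23.8, 76.2; 8.00: 34.2, 64.4

(each reading ± 0.5 percentage points)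

- as a solid, counted per litre of solution: solid reagent
- at the start none of the solid reagent is in solution

* target at 12 h, in percent of the substrate charged
* the change that raises the amount of target at 12 h, in percent of the substrate charged most ("none" if none brings more than 2 percentage points) (violet / blue / green / none)
* amount of target at 12 h, in percent of the substrate charged, after blue

- violet: doubling the dissolution coefficient of the solid reagent, all else as stated
- blue: doubling the amount of free catalyst, all else as stated
- green: doubling the solubility of the solid reagent, all else as stated

For whoever takes over: the flask holds substrate, free catalyst and solid reagent, with none of that solid in solution at the start. On the straight stretch the midnight run made target at 0.969 mM h⁻¹ and the dawn run at 1.45 mM h⁻¹, in step with the charge. In the dawn run the slope held while substrate fell to 64.4%, but a straight line does not by itself give the order in [substrate]: [partner], the dissolved solid reagent, which we cannot read, may be rising meanwhile.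

We carry the draw, the target made per litre per hour on the straight stretch, 1.95 mM h⁻¹ for this flask. After the dawn run's lag of 1.16 h, our own reckoning gives 54.2% target at 12 h. Don't count on more free catalyst: a doubled draw asks 46.8 mM by then, about the whole solid charge of 46.8 mM. We would look to the solid first.

The forecast gives 53%, blue as the best change and 90% after it, holding that “Dissolution is not limiting”.

The flask gives 51.1%; green brings 25 percentage points, blue 12 points, reaching 63.4%.

    partner + free catalyst ⇌ catalyst intermediate A (K = 24.0 L mol⁻¹, k = 1300 L mol⁻¹ h⁻¹)
    solid reagent ⇌ partner, rate k2*(cs2 - [partner]) while solid is left; crystals form when [partner] > cs2 (solubility = 25.0 mM, k = 0.110 h⁻¹)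
    catalyst intermediate C → free catalyst + target (k = 5100 h⁻¹)
    partner + target → over-reaction product (k = 1.20 L mol⁻¹ h⁻¹)
    catalyst intermediate A ⇌ catalyst intermediate B (K = 2.80, k = 260 h⁻¹)
    substrate + catalyst intermediate B → catalyst intermediate C (k = 1200 L mol⁻¹ h⁻¹)

By 12 h the dissolving can deliver at most 84.6% into a solution kept empty, an average of 2.75 mM h⁻¹. From 6.00 h to 12 h this flask's draw was 1.83 mM h⁻¹, less than reckoned. Averaged over 12 h, doubled catalyst drew 2.06 mM h⁻¹ against this flask's 1.66 mM h⁻¹, a factor of 1.24.

(The readings were computed from invented constants.)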